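The data were computed with made-up constants; noise was put on by code.

**The ledger.** Every part of the Z charged stands somewhere: as free Z, as L, or in an unseen form, and these fractions sum to one.

| flask | Z | D | Q | remark | time |
|---|---|---|---|---|---|
| ochre | 0.010 M | 0.010 mM | 14 mM (fed, over 12 h) | run made earlier |  |
| violet | 0.010 M | 0.010 mM | 22 mM (fed, over 12 h) | run made earlier |  |
| red | 0.015 M | 0.010 mM | 10 mM (fed, over 12 h) | run made earlier |  |
| flask | 0.010 M | 0.0100 mM | 10.0 mM (fed, over 12 h) |  | 12 h |

- ochre (time / h: Z / %, L / %): 0.833: 87, 7; 2.00: 69, 21; 4.00: 55, 35; 10.0: 33, 65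
- violet (time / h: Z / %, L / %): 0.833: 87, 8; 2.00: 70, 19; 4.00: 61, 34; 10.0: 32, 66
- red (time / h: Z / %, L / %): 2.50: 62, 25; 5.00: 44, 41; 8.00: 36, 54; 10.0: 31, 65

(readings scatter by 1.5 percentage points)

- D is the free proton; pH is minus the decimal logarithm of its molar concentration
- the numbers in the tables scatter by 1.5 percentage points (one standard deviation)
- a reading of Z is of its free form alone

* part of the Z that has reacted at 12 h
* pH of the solution at 12 h

**The entries.** In the ochre run at 4.00 h, Z holds 55% and L holds 35%, so 10.0% sits unseen. At 10.0 h that entry has shrunk to 2.00%, and a reading scatters by 1.5 percentage points. By then nearly all of the Z used in the ochre run reads as L.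

**The mean constant.** At 10.0 h free Z reads 33%, 32% and 31% in the ochre, violet and red runs, though Q runs from 10 mM to 22 mM and Z from 0.010 M to 0.015 M. The fraction left barely follows those charges, so one pseudo-first-order constant can stand in for the bent curve. Their mean, 32.0%, gives the mean constant, minus the natural logarithm of the fraction left divided by the time: 0.114 h⁻¹.

**Its error.** From 4.00 h to 10.0 h, the ochre and violet runs together read 0.0965 h⁻¹, slower than the mean. At 12 h the mean constant leaves 25.5% of Z, and the late constant leaves 26.4%, a difference of 0.9 points. This reckoning therefore commits to 73.6% to 74.5% reacted.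

**The forecast.** It gives 73% reacted (68% to 78%) and pH 5.1 (4.7 to 5.7), so its part reacted is slightly less than the low end of this reckoning: “Extrapolating from 32% at 10 h gives about 27% Z at 12 h”.

**The result.**

    X + Q → J (k = 8.70 L mol⁻¹ min⁻¹)
    Z + D → X + D + L (k = 150 L mol⁻¹ min⁻¹)
    X ⇌ G + D, settled at all times (K = 1.60 × 10⁻⁸ M)
    Z + X ⇌ E, settled at all times (K = 290 L mol⁻¹)
    Z → X + L (k = 3.90 × 10⁻⁴ min⁻¹)

The flask gives 73.4% reacted and pH 4.98. At 12.0 h in this flask, the reaction of Z + D to X + D + L uses Z faster than the reaction of Z to X + L does, by a factor of 4.0. The mean constant 0.114 h⁻¹ leaves 25.5% at 12 h, where the flask holds 26.6% of Z. For the same flask read at 30 h, it leaves 3.27%, and the flask holds 3.76%.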